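The runs were generated by integration for an exercise; noise was put on by code.

**Open the books.** Take Z as the limiting reagent of this flask by the charges, since its 20.8 mM stands below the 26 mM of E, and enter every millimole of it in a ledger. At one Z per D, the ceiling for D is 80.0% of the E charged.

| flask | E | Z | remark | time |
|---|---|---|---|---|
| violet | 26 mM | 20.8 mM | the very flask that is asked about, followed so far |  |
| flask | 26 mM | 20.8 mM |  | 8.0 d |

violet run (percent of the E charged)

| time / d | D / % | X / % |
|---|---|---|
| 0.500 | 9.5 | 0.4 |
| 0.833 | 16.3 | 0.8 |
| 1.25 | 20.8 | 0.5 |
| 1.67 | 27.6 | 0 |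
| 2.50 | 36.0 | 0.6 |
| 3.00 | 34.3 | 0 |

(standard deviation of a reading: 1 percentage point)

1. D and X together at 8.0 d, in percent of the E charged
2. concentration of G in solution at 8.0 d, in percent of saturation

- D is meant together with its X
- solid, in amounts per volume of the solution: E, X
- what was read earlier has a scatter of 1 percentage point, one standard deviation
- at the start none of E is in solution
- G is what E becomes in solution
- G means what is dissolved; the solid is not counted in it

**First entry.** Add X to D in each reading. The sum climbs, then reads as a stall within the scatter: the last two readings average 35.4%, which reads as 9.22 mM of D. That is 44.3% of the Z charged; call this part of the Z found in D at the stall the stall share.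

**Open entry.** Leave the other 11.6 mM of Z open: the readings are of D and X.

**Commit.** As my own reckoning, hold the stall at 35.4% for 8.0 d, under the ceiling. More Z stands open than the readings put in D, yet the last two readings do not rise, so if that Z is still free, put dissolved G far below saturation.

**The result.** The forecast says 63% and 85%, on the ground that “the rate follows remaining Z”. This flask gives 31.1% and 3.42%.

    E ⇌ G, rate k1*(cs1 - [G]) while solid is left; crystals form when [G] > cs1 (solubility = 17.0 mM, k = 6.70 × 10⁻⁴ min⁻¹)
    G + Z ⇌ D (K = 1900 M⁻¹, k = 0.110 M⁻¹ min⁻¹)
    2 G → Q (k = 0.180 M⁻¹ min⁻¹)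
    X ⇌ D, rate k4*(cs4 - [D]) while solid is left; crystals form when [D] > cs4 (solubility = 10.0 mM, k = 0.0480 min⁻¹)
    Z ⇌ J (K = 1.30, k = 8.90 × 10⁻⁴ min⁻¹)

**Books closed.** The held stall stands 4.3 percentage points above the result. In this flask at 8.00 d, D and X hold 38.9% of the charged Z against the stall share of 44.3%. E stands at 0%, Z keeps 26.8% of its own charge and J stands at 7.14 mM, and D, X, Z and J together close at 20.8 mM. Now take the neighbour flask with 83 mM of Z. The stall share promises 36.8 mM of D, more than the 26 mM of E charged, so E becomes the limiting reagent of the reckoning. That neighbour flask gives 82.2%, which is 25.7% of its Z, with E at 0%, Q at 17.0% of the E charged and Z at 32.3% of its own charge.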